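All constants are those of an exercise.

If the next run is to give more target from the same charges, the question is how long I keep the flask warm.

all flasks: substrate 0.050 M; partner 0.0500 M; reagent 0.125 M; capture agent 0.0150 M; time 15 h
- dusk: temperature 15 °C
- summer: at 15 °C until 3.0 h, from then on at 0 °C
- autumn: temperature 0 °C

    reagent + partner → second intermediate (k1 = 0.726 /M/h, Ea1 = 67.0 kJ/mol)
    open intermediate + second intermediate → target (k2 = 0.841 /M/h, Ea2 = 63.0 kJ/mol)
    crystals ⇌ target, rate k3*(cs3 - [target]) while solid is left; crystals form when [target] > cs3 (cs3 = 4.5 mM, k3 = 3.99 /h)
    second intermediate + capture agent → trapped intermediate (k4 = 2.24 /M/h, Ea4 = 47.0 kJ/mol)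
    substrate + reagent → open intermediate (k5 = 5.61 /M/h, Ea5 = 48.0 kJ/mol)
    substrate + second intermediate → side product (k6 = 2.17 /M/h, Ea6 = 73.0 kJ/mol)
    (constants at 0 °C)

- what is said of target includes crystals
- crystals is a solid; its amount is given per volume of the solution
- constants are those at 0 °C; use the activation energies for any other temperature

- the flask with the highest amount of target, in percent of the substrate charged ("all alike" if they lie within 1.5 percentage points) (dusk / summer / autumn / all alike)
- final target, as a percentage of the substrate charged, in dusk
- final target, as a percentage of the substrate charged, in summer
- final target, as a percentage of the substrate charged, in autumn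

Reagent turns substrate into open intermediate, and partner into second intermediate; these two then join to give target, while capture agent takes second intermediate away. I write o for the fraction of the substrate charge standing as open intermediate and c for the fraction of the capture charge left. The routes to target and to capture then each have a pseudo-first-order rate, its constant times its charge times its fraction. Reagent consumes the substrate with a starting lifetime of 1.43 h at 0 °C, well inside the 15 h run. So, as an estimate for the stretch in which both fractions stand near one, I set o and c to one:

target share = target rate / (target rate + capture rate)

at 0 °C: 0.0420 /h against 0.0336 /h, share 55.6%

at 15 °C: 0.178 /h against 0.0987 /h, share 64.4%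

This ratio is the part of the second intermediate leaving that becomes target rather than being captured: the target share. Warmth does not spend it, since the share at 15 °C is larger. With o and c at one, warmth also shortens the lifetime of second intermediate, the inverse of the two rates summed, from 13.2 h to 3.61 h, which is well under the run. My reckoning gives an order and no yields: dusk, then summer, then autumn. So I keep the flask at 15 °C throughout and do not cool it at 3.0 h.

The forecast names dusk, with 50% in dusk, 23% in summer and 13% in autumn. Its ground: “The second intermediate forms slowly and is consumed slowly at 0 °C”.

The flask gives 45.3% in dusk, the most, 21.3% in summer and 11.7% in autumn. In autumn, target over target plus trapped intermediate reads 56.2% over the whole run, whereas the reckoned 55.6% holds for o and c at one, and autumn ends with o at 85.8% and c at 69.6%. The neighbour is summer with 0.031 M of reagent, 0.620 equiv, where reagent is the limiting reagent, with 1.6% left. It ends with o at 47.3% and c at 92.1%, so the target share with the 0 °C constants is 39.1%. Over its whole run that neighbour reads 38.0% as target over target plus trapped intermediate, with target at 1.46%.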